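Atom numbers are labdane numbers: ring A = C1–C5 + C10, ring B = C5–C10, side chain C11–C16, acid carbon C17. Retrosynthetic cuts, in order: O–CHO; C8–C17 (carbonylation of the Δ7 enol triflate of an 8-ketone); C9–C10 together with C4–C5 in one event; C6–C7 (enolate alkylation); C8=C9 (Wittig).
Enabling feature: in ring A the CH carbon C5 lies between two quaternary carbons, C4 (gem-dimethyl) and C10 (angular methyl). Moving C4 back from C5 to C10 shrinks ring A to a 1,2,2-trimethylcyclopentane that carries C5 as a side-chain carbinol. This is the five-membered ring of camphor with all three ring-A methyl groups already in place.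
Forward: a cyclopentyl methyl ketone from (−)-camphoric acid is alkylated with a C7–C15 dibromide from (S)-citronellol. Ionisation at C5 then enlarges the cyclopentane to ring A and closes ring B on an allylsilane in the same step. The helper methylene is ozonised off and C17 is put in with CO.
Stereochemistry: C13 comes from (S)-citronellol and C10 from C1 of camphoric acid. C5 comes from a CBS reduction and is inverted in the shift. C9 comes from the alkene geometry in a chair closure and stays correctable at the 8-ketone.
Key step: step 12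

Assumption: (1S,3R)-(−)-camphoric acid and (S)-(−)-citronellol are both taken as commercial single enantiomers.

Step 1
Reactants: 1 (1S,3R)-camphoric acid
Product: 3 (1S,3R)-3-[(1,3-dioxoisoindolin-2-yl)oxycarbonyl]-1,2,2-trimethylcyclopentane-1-carboxylic acid, via camphoric anhydride 2 (not isolated)
Conditions: DIC (1.0 equiv), CH2Cl2, 0 °C to rt; then N-hydroxyphthalimide, DMAP (10 mol %), rt
Reagents that add atoms: N-hydroxyphthalimide, O=C1c2ccccc2C(=O)N1O
Why: Carbodiimide dehydration closes the cis-1,3-diacid to its cyclic anhydride and DMAP-catalysed acyl transfer (Steglich-type esterification) should open it only at the secondary C3 carbonyl, because the other carbonyl sits on a quaternary carbon next to a second quaternary carbon, and no stereocentre is touched.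

Step 2
Reactants: 3 mono N-hydroxyphthalimide ester
Product: 4 (1S)-1,2,2-trimethylcyclopentane-1-carboxylic acid
Conditions: Ru(bpy)3Cl2 (1 mol %), Hantzsch ester (1.5 equiv), DMF, blue LEDs, rt
Reagents that add atoms: none
Why: Photoredox reductive decarboxylation of a redox-active ester (the modern form of the Barton decarboxylation) breaks the N–O bond by single-electron reduction, CO2 is lost and the secondary radical takes a hydrogen atom from the Hantzsch ester, which erases the former C3 stereocentre and leaves the quaternary centre intact.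

Step 3
Reactants: 4 (1S)-1,2,2-trimethylcyclopentane-1-carboxylic acid
Product: 5 1-[(1S)-1,2,2-trimethylcyclopentyl]ethan-1-one
Conditions: MeLi (2.2 equiv), Et2O, 0 °C to rt; aq. NH4Cl
Reagents that add atoms: methyllithium, [Li]C
Why: In this ketone synthesis from a carboxylic acid and methyllithium the lithium carboxylate takes up one further methyllithium and the hindered adduct survives until the quench, so over-addition should not occur and the quaternary stereocentre is not involved.

Step 4
Reactants: 6 (S)-citronellol
Product: 7 (S)-citronellyl tert-butyldimethylsilyl ether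
Conditions: TBSCl, imidazole, CH2Cl2, rt
Reagents that add atoms: tert-butyldimethylsilyl chloride, CC(C)(C)[Si](C)(C)Cl
Why: Imidazole-promoted silylation of a primary alcohol gives a group that withstands ozone, hydride, enolate, Grignard and triflation chemistry and falls in the last step.

Step 5
Reactants: 7 (S)-citronellyl tert-butyldimethylsilyl ether
Product: 9 (4S)-6-(tert-butyldimethylsilyloxy)-4-methylhexanal, via secondary ozonide 8 (not isolated)
Conditions: O3, CH2Cl2, −78 °C; then Me2S, −78 °C to rt
Reagents that add atoms: ozone, [O-][O+]=O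
Why: Ozonolysis with reductive work-up cleaves the only C=C bond and turns the olefinic CH into the aldehyde carbon that becomes C9, the remote C13 centre being untouched.

Step 6
Reactants: 9 (4S)-6-(tert-butyldimethylsilyloxy)-4-methylhexanal
Product: 10 ethyl (2Z,6S)-2-bromo-8-(tert-butyldimethylsilyloxy)-6-methyloct-2-enoate
Conditions: Ph3P=CHCO2Et, NBS, CH2Cl2, −20 °C; then 9, rt
Reagents that add atoms: ethyl (triphenylphosphoranylidene)acetate, CCOC(=O)C=P(c1ccccc1)(c1ccccc1)c1ccccc1; N-bromosuccinimide, O=C1CCC(=O)N1Br
Why: Wittig olefination with the stabilised α-bromo ylide made in the flask puts the ester trans to the alkyl chain, which is the Z-bromoalkene geometry that later places C11 trans to C7.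

Step 7
Reactants: 10 ethyl (2Z,6S)-2-bromo-8-(tert-butyldimethylsilyloxy)-6-methyloct-2-enoate
Product: 11 (2Z,6S)-2-bromo-8-(tert-butyldimethylsilyloxy)-6-methyloct-2-en-1-ol
Conditions: i-Bu2AlH (2.2 equiv), CH2Cl2, −78 °C; aq. potassium sodium tartrate
Reagents that add atoms: none
Why: Diisobutylaluminium hydride reduces the unsaturated ester in 1,2-fashion to the allylic alcohol at low temperature without touching the vinyl bromide or the silyl ether.

Step 8
Reactants: 11 (2Z,6S)-2-bromo-8-(tert-butyldimethylsilyloxy)-6-methyloct-2-en-1-ol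
Product: 12 (3S,6Z)-7,8-dibromo-3-methyloct-6-en-1-yl tert-butyldimethylsilyl ether
Conditions: CBr4, PPh3, CH2Cl2, 0 °C
Reagents that add atoms: carbon tetrabromide, BrC(Br)(Br)Br
Why: The Appel bromination replaces the primary allylic hydroxyl under neutral conditions with retention of the alkene geometry.

Step 9
Reactants: 5 1-[(1S)-1,2,2-trimethylcyclopentyl]ethan-1-one; 12 (3S,6Z)-7,8-dibromo-3-methyloct-6-en-1-yl tert-butyldimethylsilyl ether
Product: 14 (4Z,8S)-4-bromo-10-(tert-butyldimethylsilyloxy)-8-methyl-1-[(1S)-1,2,2-trimethylcyclopentyl]dec-4-en-1-one, via lithium enolate 13 (not isolated)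
Conditions: LiN(i-Pr)2 (LDA, 1.0 equiv), THF, −78 °C; then 12, DMPU, −78 to −20 °C
Reagents that add atoms: none
Why: Kinetic enolate alkylation (SN2 at the primary allylic bromide) forms C6–C7, ketone 5 can enolise only towards its methyl group so that one regioisomer is possible, and the vinylic bromide is inert.

Step 10
Reactants: 14 bromo ketone
Product: 15 (1S,4Z,8S)-4-bromo-10-(tert-butyldimethylsilyloxy)-8-methyl-1-[(1S)-1,2,2-trimethylcyclopentyl]dec-4-en-1-ol
Conditions: (R)-2-methyl-CBS-oxazaborolidine (20 mol %), BH3·SMe2, THF, −20 to 0 °C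
Reagents that add atoms: none
Why: In the Corey–Bakshi–Shibata reduction the (R)-oxazaborolidine tells the tertiary cyclopentyl group (large) from the CH2 chain (small) and delivers hydride to the face that gives the (S)-carbinol at C5, while the electron-poor bromoalkene resists hydroboration.

Step 11
Reactants: 15 bromo carbinol
Product: 16 (1S,4Z,8S)-10-(tert-butyldimethylsilyloxy)-8-methyl-1-[(1S)-1,2,2-trimethylcyclopentyl]-4-[(trimethylsilyl)methyl]dec-4-en-1-ol
Conditions: Me3SiCH2MgCl (3 equiv), Pd(PPh3)4 (5 mol %), THF, 50 °C
Reagents that add atoms: (trimethylsilyl)methylmagnesium chloride, C[Si](C)(C)C[Mg]Cl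
Why: In this Kumada coupling, oxidative addition of zerovalent palladium to the vinyl bromide, transmetalation with the β-hydrogen-free Grignard reagent and reductive elimination proceed with retention of geometry, the first equivalent of Grignard reagent only deprotonating the hydroxyl group.

Step 12
Reactants: 16 allylsilane carbinol
Product: 18 (13S)-15-(tert-butyldimethylsilyloxy)labd-8(17)-ene (trans-decalin with H-5 and H-9 α and 10-CH3 β), via secondary triflate 17 (not isolated)
Conditions: Tf2O (1.2 equiv), 2,6-di-tert-butyl-4-methylpyridine (3 equiv), CH2Cl2, −78 to 0 °C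
Reagents that add atoms: trifluoromethanesulfonic anhydride, O=S(=O)(OS(=O)(=O)C(F)(F)F)C(F)(F)F (its triflyl group stands in 17 only)
Why: Proposed new method: triflation makes the neopentylic C5–O bond a nucleofuge that can hardly be displaced or eliminated, so ionisation should be σ-assisted, the C10–C4 bond anti to C5–OTf migrating to C5 (Wagner–Meerwein 1,2-shift) while allylsilane carbon C9 attacks the emerging tertiary C10 cation from the face opposite the one that C4 leaves and the Me3Si group is lost to triflate, leaving the 8(17)-methylene group. The closest known reaction types are the solvolytic cyclopentylcarbinyl-to-cyclohexyl ring enlargement, the allylsilane-terminated cation–olefin cyclisation and, in nature, the C-ring enlargement that precedes D-ring closure in protosterol formation, but their union in one sulfonate-triggered event on such a substrate is not known. Ring A arises from the cyclopentane by the 1,2-shift (enlargement by one atom, C5 being inserted between C10 and C4), and ring B closes in a 6-endo-trig mode at the C8=C9 bond through a chair-like transition state. C5 is set by inversion at the (S)-carbinol carbon of step 10, C10 by anti replacement of C4 at the camphor-derived (S)-quaternary carbon (if a free cation intervenes, the equatorial chain on C5 leads to the same trans-decalin), and C9 by the Z-allylsilane geometry, which places the side chain equatorial. The step needs migration of C4 rather than of C1 or the methyl group, which should be secured by the higher migratory aptitude of the fully substituted carbon, the relief of strain between the vicinal quaternary carbons and the ring enlargement itself, and it needs ring closure to outrun proton loss, which the high π-nucleophilicity of the allylsilane and the hindered non-nucleophilic base should secure.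

Step 13
Reactants: 18 (13S)-15-(tert-butyldimethylsilyloxy)labd-8(17)-ene
Product: 20 (13S)-15-(tert-butyldimethylsilyloxy)-17-norlabdan-8-one, via spiro ozonide 19 (not isolated)
Conditions: O3, CH2Cl2, −78 °C; then Me2S, −78 °C to rt
Reagents that add atoms: ozone, [O-][O+]=O
Why: Ozonolysis of the only alkene removes the helper methylene carbon and gives the 8-ketone, next to which C9 keeps, or by enolisation reaches, the more stable equatorial side chain.

Step 14
Reactants: 20 (13S)-15-(tert-butyldimethylsilyloxy)-17-norlabdan-8-one
Product: 22 (13S)-15-(tert-butyldimethylsilyloxy)-17-norlabd-7-en-8-yl trifluoromethanesulfonate, via potassium enolate 21 (not isolated)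
Conditions: KN(SiMe3)2 (KHMDS), THF, −78 °C; then PhNTf2, −78 to 0 °C
Reagents that add atoms: N-phenylbis(trifluoromethanesulfonimide), O=S(=O)(N(c1ccccc1)S(=O)(=O)C(F)(F)F)C(F)(F)F
Why: Kinetic deprotonation by the bulky amide takes a C7 hydrogen rather than the hindered tertiary C9 hydrogen, and O-triflation of the enolate fixes the C7=C8 double bond (enol triflate formation).

Step 15
Reactants: 22 vinyl triflate
Product: 23 (13S)-15-(tert-butyldimethylsilyloxy)labd-7-en-17-oic acid
Conditions: Pd(OAc)2 (5 mol %), 1,1'-bis(diphenylphosphino)ferrocene (10 mol %), CO (1 atm), H2O, Et3N, DMF, 60 °C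
Reagents that add atoms: carbon monoxide, [C-]#[O+]; water, O
Why: Palladium-catalysed hydroxycarbonylation of a vinyl triflate (oxidative addition, CO insertion, hydrolysis of the acylpalladium species) installs C17 as the free acid on the existing C7=C8 bond without touching C9.

Step 16
Reactants: 23 (13S)-15-(tert-butyldimethylsilyloxy)labd-7-en-17-oic acid
Product: 25 (13S)-15-formyloxylabd-7-en-17-oic acid (target CNP0185418.1), via hydroxy acid 24 (not isolated)
Conditions: HCO2H (98 %), rt to 40 °C
Reagents that add atoms: formic acid, O=CO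
Why: Formic acid solvolyses the primary silyl ether and esterifies the freed alcohol in the same flask (Fischer-type formylation), whereas the hindered conjugated acid is left as it is and no stereocentre is affected.

Compound list
1 | (1S,3R)-(−)-camphoric acid | C[C@]1(C(=O)O)CC[C@@H](C(=O)O)C1(C)C | starting material
2 | (1S,3R)-camphoric anhydride | C[C@]1(C(=O)OC2=O)CC[C@@H]2C1(C)C | intermediate
3 | (1S,3R)-3-[(1,3-dioxoisoindolin-2-yl)oxycarbonyl]-1,2,2-trimethylcyclopentane-1-carboxylic acid | C[C@]1(C(=O)O)CC[C@@H](C(=O)ON2C(=O)c3ccccc3C2=O)C1(C)C | intermediate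
4 | (1S)-1,2,2-trimethylcyclopentane-1-carboxylic acid | C[C@]1(C(=O)O)CCCC1(C)C | intermediate
5 | 1-[(1S)-1,2,2-trimethylcyclopentyl]ethan-1-one | C[C@]1(C(C)=O)CCCC1(C)C | intermediate
6 | (S)-(−)-citronellol | CC(C)=CCC[C@H](C)CCO | starting material
7 | (S)-citronellyl tert-butyldimethylsilyl ether | CC(C)=CCC[C@H](C)CCO[Si](C)(C)C(C)(C)C | intermediate
8 | secondary ozonide of 7 (1,2,4-trioxolane, acetal carbon unassigned) | CC1(C)OOC(CC[C@H](C)CCO[Si](C)(C)C(C)(C)C)O1 | intermediate
9 | (4S)-6-(tert-butyldimethylsilyloxy)-4-methylhexanal | O=CCC[C@H](C)CCO[Si](C)(C)C(C)(C)C | intermediate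
10 | ethyl (2Z,6S)-2-bromo-8-(tert-butyldimethylsilyloxy)-6-methyloct-2-enoate | CCOC(=O)/C(Br)=C/CC[C@H](C)CCO[Si](C)(C)C(C)(C)C | intermediate
11 | (2Z,6S)-2-bromo-8-(tert-butyldimethylsilyloxy)-6-methyloct-2-en-1-ol | OC/C(Br)=C/CC[C@H](C)CCO[Si](C)(C)C(C)(C)C | intermediate
12 | (3S,6Z)-7,8-dibromo-3-methyloct-6-en-1-yl tert-butyldimethylsilyl ether | BrC/C(Br)=C/CC[C@H](C)CCO[Si](C)(C)C(C)(C)C | intermediate
13 | lithium enolate of 5 | C[C@]1(C(=C)O[Li])CCCC1(C)C | intermediate
14 | (4Z,8S)-4-bromo-10-(tert-butyldimethylsilyloxy)-8-methyl-1-[(1S)-1,2,2-trimethylcyclopentyl]dec-4-en-1-one | C[C@]1(C(=O)CC/C(Br)=C/CC[C@H](C)CCO[Si](C)(C)C(C)(C)C)CCCC1(C)C | intermediate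
15 | (1S,4Z,8S)-4-bromo-10-(tert-butyldimethylsilyloxy)-8-methyl-1-[(1S)-1,2,2-trimethylcyclopentyl]dec-4-en-1-ol | C[C@]1([C@@H](O)CC/C(Br)=C/CC[C@H](C)CCO[Si](C)(C)C(C)(C)C)CCCC1(C)C | intermediate
16 | (1S,4Z,8S)-10-(tert-butyldimethylsilyloxy)-8-methyl-1-[(1S)-1,2,2-trimethylcyclopentyl]-4-[(trimethylsilyl)methyl]dec-4-en-1-ol | C[C@]1([C@@H](O)CC/C(C[Si](C)(C)C)=C/CC[C@H](C)CCO[Si](C)(C)C(C)(C)C)CCCC1(C)C | intermediate
17 | secondary triflate of 16 | C[C@]1([C@@H](OS(=O)(=O)C(F)(F)F)CC/C(C[Si](C)(C)C)=C/CC[C@H](C)CCO[Si](C)(C)C(C)(C)C)CCCC1(C)C | intermediate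
18 | (13S)-15-(tert-butyldimethylsilyloxy)labd-8(17)-ene | C[C@H](CCO[Si](C)(C)C(C)(C)C)CC[C@H]1C(=C)CC[C@H]2C(C)(C)CCC[C@]12C | intermediate
19 | spiro ozonide of 18 (spiro carbon unassigned) | C[C@H](CCO[Si](C)(C)C(C)(C)C)CC[C@H]1C2(OCOO2)CC[C@H]3C(C)(C)CCC[C@]13C | intermediate
20 | (13S)-15-(tert-butyldimethylsilyloxy)-17-norlabdan-8-one | C[C@H](CCO[Si](C)(C)C(C)(C)C)CC[C@H]1C(=O)CC[C@H]2C(C)(C)CCC[C@]12C | intermediate
21 | potassium Δ7-enolate of 20 | C[C@H](CCO[Si](C)(C)C(C)(C)C)CC[C@H]1C(O[K])=CC[C@H]2C(C)(C)CCC[C@]12C | intermediate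
22 | (13S)-15-(tert-butyldimethylsilyloxy)-17-norlabd-7-en-8-yl trifluoromethanesulfonate | C[C@H](CCO[Si](C)(C)C(C)(C)C)CC[C@H]1C(OS(=O)(=O)C(F)(F)F)=CC[C@H]2C(C)(C)CCC[C@]12C | intermediate
23 | (13S)-15-(tert-butyldimethylsilyloxy)labd-7-en-17-oic acid | C[C@H](CCO[Si](C)(C)C(C)(C)C)CC[C@H]1C(C(=O)O)=CC[C@H]2C(C)(C)CCC[C@]12C | intermediate
24 | (13S)-15-hydroxylabd-7-en-17-oic acid | C[C@H](CCO)CC[C@H]1C(C(=O)O)=CC[C@H]2C(C)(C)CCC[C@]12C | intermediate
25 | (13S)-15-formyloxylabd-7-en-17-oic acid (CNP0185418.1) | C[C@H](CCOC=O)CC[C@H]1C(C(=O)O)=CC[C@H]2C(C)(C)CCC[C@]12C | target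

Total step count: 16. Longest linear sequence: 13 steps (steps 4 to 16, from (S)-citronellol).

Steps most likely to fail

1. Step 12.
- What may go wrong: migration and ring closure may not mesh. Possible causes are a shift of the wrong group from C10, proton loss from the ring-enlarged cation before closure, or attack of the triflating agent or of adventitious acid on the allylsilane.
- Fallback: it sets out from 15 and comes back at 18. The two bond changes are taken apart, and the nucleophile is installed only after ring A has its final size.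
- First, carbinol 15 is converted with MsCl and Et3N into the secondary mesylate F1. Its vinyl bromide is too poor a π-nucleophile to interfere.
- Buffered solvolysis (aqueous acetone or aqueous trifluoroethanol, CaCO3) is the classical Wagner–Meerwein ring enlargement of a 1-(1-methylcyclopentyl)alkyl sulfonate. It should give the ring-enlarged bromo tertiary cyclohexanol F2, and either configuration at the new carbinol carbon serves.
- Kumada coupling as in step 11 gives the allylsilane tertiary alcohol F3.
- Ionisation of the tertiary alcohol with SnCl4 in CH2Cl2 at −78 °C and allylsilane-terminated cyclisation, both known reaction types, lead to 18.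

2. Step 10.
- What may go wrong: the ketone is flanked by two contiguous quaternary carbons, so reduction may be slow. The inherent Felkin-type facial bias of the quaternary centre opposes the catalyst, so facial selectivity may be poor.
- Fallback: it sets out from 14 and comes back at 15. Catalyst control is given up for separation and recycling.
- Ketone 14 is reduced with LiAlH4 or NaBH4, and the two C5 epimers, which are diastereomers, are separated by chromatography.
- The unwanted (1R)-carbinol F4 is oxidised back to 14 with Dess–Martin periodinane and put through again.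

3. Step 15.
- What may go wrong: oxidative addition and CO insertion at the hindered triflate next to the C9 side chain may be slow, so that hydrolysis or reduction of the triflate competes.
- Fallback: it sets out from 20 and comes back at 23 by a Shapiro reaction, without palladium.
- Ketone 20 is condensed with 2,4,6-triisopropylbenzenesulfonyl hydrazide to the trisylhydrazone F5.
- n-BuLi (2.2 equiv, THF, −78 to 0 °C) removes the N–H and a C7 hydrogen, and loss of sulfinate and nitrogen gives the Δ7 vinyllithium F6.
- F6 is quenched with CO2 to give 23 after acidic work-up.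

Further compounds
F1 | step 12 | secondary mesylate of 15 | C[C@]1([C@@H](OS(C)(=O)=O)CC/C(Br)=C/CC[C@H](C)CCO[Si](C)(C)C(C)(C)C)CCCC1(C)C
F2 | step 12 | (2S)-2-[(3Z,7S)-3-bromo-9-(tert-butyldimethylsilyloxy)-7-methylnon-3-en-1-yl]-1,3,3-trimethylcyclohexan-1-ol (carbinol carbon unassigned) | CC1(O)CCCC(C)(C)[C@@H]1CC/C(Br)=C/CC[C@H](C)CCO[Si](C)(C)C(C)(C)C
F3 | step 12 | (2S)-2-{(3Z,7S)-9-(tert-butyldimethylsilyloxy)-7-methyl-3-[(trimethylsilyl)methyl]non-3-en-1-yl}-1,3,3-trimethylcyclohexan-1-ol (carbinol carbon unassigned) | CC1(O)CCCC(C)(C)[C@@H]1CC/C(C[Si](C)(C)C)=C/CC[C@H](C)CCO[Si](C)(C)C(C)(C)C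
F4 | step 10 | (1R,4Z,8S)-4-bromo-10-(tert-butyldimethylsilyloxy)-8-methyl-1-[(1S)-1,2,2-trimethylcyclopentyl]dec-4-en-1-ol | C[C@]1([C@H](O)CC/C(Br)=C/CC[C@H](C)CCO[Si](C)(C)C(C)(C)C)CCCC1(C)C
F5 | step 15 | 2,4,6-triisopropylbenzenesulfonylhydrazone of 20 | C[C@H](CCO[Si](C)(C)C(C)(C)C)CC[C@H]1C(=NNS(=O)(=O)c2c(C(C)C)cc(C(C)C)cc2C(C)C)CC[C@H]3C(C)(C)CCC[C@]13C
F6 | step 15 | (13S)-15-(tert-butyldimethylsilyloxy)-17-norlabd-7-en-8-yllithium | C[C@H](CCO[Si](C)(C)C(C)(C)C)CC[C@H]1C([Li])=CC[C@H]2C(C)(C)CCC[C@]12C
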